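**Retrosynthetic overview**
1. Last C–C bond: the 5,5′-biaryl bond, made by Suzuki–Miyaura coupling of oxolane boronate 18 with tetralin bromide 24; desilylation and O-debenzylation follow.
2. Both halves come from one lactone, 11 (trans-5-aryl-4-silyloxymethyl-butyrolactone): enolate benzylation with 13 or 20, then enolate hydroxylation anti to the C4 arm, sets the tertiary carbinol.
3. Oxolane half: the lactone ring is kept and its C=O reduced to CH2 (lactol, then silane). Tetralin half: the lactone is opened to a triol and the carbocycle closed by Friedel–Crafts alkylation.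
4. Lactone 11 comes from aroylsuccinate 6 by a ketoreductase-catalysed dynamic kinetic reduction (first two stereocentres), lactonisation and CO2H → CH2OH.
5. Ring order: butyrolactone (step 4) → oxolane (steps 11–12) and tetralin carbocycle (step 18) in separate branches → biaryl union (step 19).

Assumption: the ketoreductase of step 4 is picked from a commercial screening panel for the syn-(2S,3S) outcome; 1, 3, 5, 12 and 19 are bought. The stereochemical outcomes of steps 4, 10/16 and 18 are argued from precedent and have not been run.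

Abbreviations: Ar1 = 4-(benzyloxy)-3-bromo-5-methoxyphenyl; TBDPS = tert-butyldiphenylsilyl; Bn = benzyl; pin = pinacolato.

**Common lactone**

Step 1
Reactants: 1 methyl 3-bromo-4-hydroxy-5-methoxybenzoate
Product: 2 methyl 4-(benzyloxy)-3-bromo-5-methoxybenzoate
Conditions: BnBr, K2CO3, DMF, 60 °C
Reagents that add atoms: benzyl bromide, BrCc1ccccc1
Why: Williamson ether synthesis on the only acidic site; the benzyl ether survives every later step until hydrogenolysis.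

Step 2
Reactants: 2 methyl 4-(benzyloxy)-3-bromo-5-methoxybenzoate; 3 tert-butyl acetate
Product: 4 tert-butyl 3-Ar1-3-oxopropanoate
Conditions: LiN(SiMe3)2 (2.3 equiv), 3 (2.2 equiv), THF, −78 → 0 °C; aq. NH4Cl
Reagents that add atoms: none
Why: Crossed Claisen condensation of the ester enolate with a non-enolisable aryl ester, driven by deprotonation of the β-keto ester product.

Step 3
Reactants: 4 tert-butyl 3-Ar1-3-oxopropanoate; 5 methyl bromoacetate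
Product: 6 1-tert-butyl 4-methyl 2-(Ar1-carbonyl)butanedioate (racemic; the C2–H is acidic, so this centre equilibrates freely and no configuration is set here)
Conditions: K2CO3, acetone, rt
Reagents that add atoms: none
Why: SN2 C-alkylation of the stabilised β-keto ester enolate with an α-bromo ester.

Step 4
Reactants: 6 1-tert-butyl 4-methyl 2-(Ar1-carbonyl)butanedioate
Product: 8 tert-butyl (2S,3S)-2-Ar1-5-oxooxolane-3-carboxylate (2,3-trans), via hydroxy diester 7 (not isolated)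
Conditions: ketoreductase (NADPH-dependent alcohol dehydrogenase, syn-selective), NADP+ (cat.), iPrOH (15 vol %), K2HPO4/KH2PO4 buffer pH 7.5, DMSO (5 vol %), 30 °C; extract; PPTS (cat.), PhMe, 60 °C
Reagents that add atoms: none
Why: Enzymatic dynamic kinetic resolution by carbonyl reduction: C2 of 6 epimerises fast at pH 7.5 and the ketoreductase reduces only the (2S)-ketone from one face, which sets the carbinol (S) and its neighbour (S, syn); the γ-hydroxy methyl ester 7 then lactonises to the trans lactone.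

Step 5
Reactants: 8 tert-butyl (2S,3S)-2-Ar1-5-oxooxolane-3-carboxylate
Product: 9 (2S,3S)-2-Ar1-5-oxooxolane-3-carboxylic acid
Conditions: CF3CO2H/CH2Cl2 1:4, 0 °C → rt; evaporate; recrystallise
Reagents that add atoms: none
Why: Acidolysis of the tert-butyl ester (E1 loss of isobutene) leaves lactone, aryl bromide and benzyl ether alone; crystallisation of the acid upgrades dr and ee.

Step 6
Reactants: 9 (2S,3S)-2-Ar1-5-oxooxolane-3-carboxylic acid
Product: 10 (4R,5S)-5-Ar1-4-(hydroxymethyl)oxolan-2-one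
Conditions: BH3·SMe2 (1.3 equiv), THF, 0 °C → rt; then H2O
Reagents that add atoms: none
Why: Chemoselective borane reduction of a carboxylic acid (via the acyloxyborane) beside a lactone; no stereocentre is touched (the descriptor at C4 changes only through CIP priorities).

Step 7
Reactants: 10 (4R,5S)-5-Ar1-4-(hydroxymethyl)oxolan-2-one
Product: 11 (4R,5S)-5-Ar1-4-[(TBDPS-oxy)methyl]oxolan-2-one
Conditions: TBDPSCl, imidazole, DMF, 0 °C → rt
Reagents that add atoms: tert-butyl(chloro)diphenylsilane, CC(C)(C)[Si](Cl)(c1ccccc1)c1ccccc1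
Why: Silylation of the primary alcohol blocks translactonisation and puts a bulky group on the lower face for the enolate steps.

**Oxolane half**

Step 8
Reactants: 12 [3-(benzyloxy)-4-methoxyphenyl]methanol
Product: 13 2-(benzyloxy)-4-(bromomethyl)-1-methoxybenzene
Conditions: PBr3 (0.4 equiv), Et2O, 0 °C; used at once
Reagents that add atoms: phosphorus tribromide, BrP(Br)Br
Why: Bromide displacement on the activated bromophosphite of an electron-rich benzylic alcohol.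

Step 9
Reactants: 11 (4R,5S)-5-Ar1-4-[(TBDPS-oxy)methyl]oxolan-2-one; 13 2-(benzyloxy)-4-(bromomethyl)-1-methoxybenzene
Product: 14 (3S,4R,5S)-5-Ar1-3-{[3-(benzyloxy)-4-methoxyphenyl]methyl}-4-[(TBDPS-oxy)methyl]oxolan-2-one
Conditions: LiN(SiMe3)2 (1.1 equiv), THF, −78 °C; 13, DMPU, −78 → −30 °C
Reagents that add atoms: none
Why: Lactone enolate alkylation (SN2) anti to the C4 substituent gives the 3,4-trans product; this C3 centre is erased in the next step.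

Step 10
Reactants: 14 (3S,4R,5S)-5-Ar1-3-{[3-(benzyloxy)-4-methoxyphenyl]methyl}-4-[(TBDPS-oxy)methyl]oxolan-2-one
Product: 15 (3S,4R,5S)-5-Ar1-3-{[3-(benzyloxy)-4-methoxyphenyl]methyl}-3-hydroxy-4-[(TBDPS-oxy)methyl]oxolan-2-one
Conditions: KN(SiMe3)2 (1.3 equiv), THF, −78 °C; 3-phenyl-2-(phenylsulfonyl)oxaziridine (1.5 equiv), −78 °C; aq. NH4Cl
Reagents that add atoms: 3-phenyl-2-(phenylsulfonyl)oxaziridine (racemic Davis reagent), O=S(=O)(c1ccccc1)N1OC1c1ccccc1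
Why: Davis enolate hydroxylation: the oxidant should reach the tetrasubstituted potassium enolate from the face opposite the neighbouring CH2OTBDPS group, so OH ends trans to that arm and the benzyl group cis (3S).

Step 11
Reactants: 15 (3S,4R,5S)-5-Ar1-3-{[3-(benzyloxy)-4-methoxyphenyl]methyl}-3-hydroxy-4-[(TBDPS-oxy)methyl]oxolan-2-one
Product: 16 (3S,4R,5S)-5-Ar1-3-{[3-(benzyloxy)-4-methoxyphenyl]methyl}-4-[(TBDPS-oxy)methyl]oxolane-2,3-diol (lactol, both C2 epimers)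
Conditions: iBu2AlH (2.5 equiv), CH2Cl2, −78 °C; aq. KNaC4H4O6 work-up
Reagents that add atoms: none
Why: Partial reduction of a lactone to the lactol; the tetrahedral aluminate is stable at −78 °C (one equivalent is consumed by the tertiary OH).

Step 12
Reactants: 16 lactol (3S,4R,5S)-5-Ar1-3-{[3-(benzyloxy)-4-methoxyphenyl]methyl}-4-[(TBDPS-oxy)methyl]oxolane-2,3-diol
Product: 17 (3S,4R,5S)-5-Ar1-3-{[3-(benzyloxy)-4-methoxyphenyl]methyl}-4-[(TBDPS-oxy)methyl]oxolan-3-ol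
Conditions: Et3SiH (5 equiv), BF3·OEt2 (2 equiv), CH2Cl2, −78 → −40 °C; aq. NaHCO3
Reagents that add atoms: none
Why: Ionic hydrogenation of the lactol through its oxocarbenium ion; the lactol ionises far faster than the bromo-deactivated 2-aryl ether at low temperature, and no stereocentre is involved.

Step 13
Reactants: 17 (3S,4R,5S)-5-Ar1-3-{[3-(benzyloxy)-4-methoxyphenyl]methyl}-4-[(TBDPS-oxy)methyl]oxolan-3-ol
Product: 18 (3S,4R,5S)-5-[4-(benzyloxy)-3-methoxy-5-(4,4,5,5-tetramethyl-1,3,2-dioxaborolan-2-yl)phenyl]-3-{[3-(benzyloxy)-4-methoxyphenyl]methyl}-4-[(TBDPS-oxy)methyl]oxolan-3-ol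
Conditions: B2pin2 (1.5 equiv), Pd(dppf)Cl2 (5 mol %), KOAc (3 equiv), 1,4-dioxane, 90 °C
Reagents that add atoms: bis(pinacolato)diboron, CC1(C)OB(OC1(C)C)B1OC(C)(C)C(C)(C)O1
Why: Miyaura borylation of the aryl bromide; the free tertiary alcohol and silyl ether are tolerated.

**Tetralin half**

Step 14
Reactants: 19 [4-(benzyloxy)-3-methoxyphenyl]methanol
Product: 20 1-(benzyloxy)-4-(bromomethyl)-2-methoxybenzene
Conditions: PBr3 (0.4 equiv), Et2O, 0 °C; used at once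
Reagents that add atoms: phosphorus tribromide, BrP(Br)Br
Why: Same alcohol-to-bromide substitution as step 8.

Step 15
Reactants: 11 (4R,5S)-5-Ar1-4-[(TBDPS-oxy)methyl]oxolan-2-one; 20 1-(benzyloxy)-4-(bromomethyl)-2-methoxybenzene
Product: 21 (3S,4R,5S)-5-Ar1-3-{[4-(benzyloxy)-3-methoxyphenyl]methyl}-4-[(TBDPS-oxy)methyl]oxolan-2-one
Conditions: LiN(SiMe3)2 (1.1 equiv), THF, −78 °C; 20, DMPU, −78 → −30 °C
Reagents that add atoms: none
Why: Lactone enolate alkylation (SN2) anti to the C4 substituent, as in step 9.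

Step 16
Reactants: 21 (3S,4R,5S)-5-Ar1-3-{[4-(benzyloxy)-3-methoxyphenyl]methyl}-4-[(TBDPS-oxy)methyl]oxolan-2-one
Product: 22 (3S,4R,5S)-5-Ar1-3-{[4-(benzyloxy)-3-methoxyphenyl]methyl}-3-hydroxy-4-[(TBDPS-oxy)methyl]oxolan-2-one
Conditions: KN(SiMe3)2 (1.3 equiv), THF, −78 °C; 3-phenyl-2-(phenylsulfonyl)oxaziridine (1.5 equiv), −78 °C; aq. NH4Cl
Reagents that add atoms: 3-phenyl-2-(phenylsulfonyl)oxaziridine (racemic Davis reagent), O=S(=O)(c1ccccc1)N1OC1c1ccccc1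
Why: Davis enolate hydroxylation anti to the CH2OTBDPS arm, as in step 10, sets the tertiary carbinol (3S).

Step 17
Reactants: 22 (3S,4R,5S)-5-Ar1-3-{[4-(benzyloxy)-3-methoxyphenyl]methyl}-3-hydroxy-4-[(TBDPS-oxy)methyl]oxolan-2-one
Product: 23 (1S,2R,3S)-1-Ar1-3-{[4-(benzyloxy)-3-methoxyphenyl]methyl}-2-[(TBDPS-oxy)methyl]butane-1,3,4-triol
Conditions: LiBH4 (3 equiv), THF, 0 °C → rt
Reagents that add atoms: none
Why: Hydride reduction of the lactone to the diol without touching aryl bromide or silyl ether; stereocentres are unchanged.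

Step 18
Reactants: 23 (1S,2R,3S)-1-Ar1-3-{[4-(benzyloxy)-3-methoxyphenyl]methyl}-2-[(TBDPS-oxy)methyl]butane-1,3,4-triol
Product: 24 (2S,3S,4S)-4-Ar1-6-(benzyloxy)-2-(hydroxymethyl)-7-methoxy-3-[(TBDPS-oxy)methyl]-1,2,3,4-tetrahydronaphthalen-2-ol
Conditions: CF3CO2H (10 equiv), CH2Cl2, 0 °C → rt; aq. NaHCO3
Reagents that add atoms: none
Why: Intramolecular Friedel–Crafts alkylation: the benzylic cation is attacked by the ring position para to OMe to close the six-membered ring, with the aryl group pseudo-equatorial and trans to the neighbouring CH2OTBDPS (4S); any oxolane formed first re-ionises and funnels to the tetralin.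

**Union and deprotection**

Step 19
Reactants: 18 oxolane boronate; 24 tetralin bromide
Product: 25 (3S,4R,5S)-5-{4-(benzyloxy)-3-[2-(benzyloxy)-5-[(1S,2S,3S)-7-(benzyloxy)-3-hydroxy-3-(hydroxymethyl)-6-methoxy-2-[(TBDPS-oxy)methyl]-1,2,3,4-tetrahydronaphthalen-1-yl]-3-methoxyphenyl]-5-methoxyphenyl}-3-{[3-(benzyloxy)-4-methoxyphenyl]methyl}-4-[(TBDPS-oxy)methyl]oxolan-3-ol
Conditions: Pd(OAc)2 (5 mol %), SPhos (10 mol %), K3PO4 (3 equiv), PhMe/H2O 10:1, degassed, 90 °C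
Reagents that add atoms: none
Why: Suzuki–Miyaura coupling; the zerovalent palladium/SPhos catalyst formed in situ handles two ortho-alkoxy partners, and the biaryl has only two ortho substituents, so no atropisomer issue arises.

Step 20
Reactants: 25 bis-TBDPS tetra-O-benzyl biaryl
Product: 26 (3S,4R,5S)-5-{4-(benzyloxy)-3-[2-(benzyloxy)-5-[(1S,2S,3S)-7-(benzyloxy)-3-hydroxy-2,3-bis(hydroxymethyl)-6-methoxy-1,2,3,4-tetrahydronaphthalen-1-yl]-3-methoxyphenyl]-5-methoxyphenyl}-3-{[3-(benzyloxy)-4-methoxyphenyl]methyl}-4-(hydroxymethyl)oxolan-3-ol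
Conditions: Bu4NF (3 equiv), THF, rt
Reagents that add atoms: none
Why: Fluoride-mediated desilylation of the two primary silyl ethers under non-acidic conditions that spare the 2-aryl oxolane.

Step 21
Reactants: 26 tetra-O-benzyl ether
Product: 27 CNP0252244.1, (3S,4R,5S)-5-{4-hydroxy-3-[2-hydroxy-5-[(1S,2S,3S)-3,7-dihydroxy-2,3-bis(hydroxymethyl)-6-methoxy-1,2,3,4-tetrahydronaphthalen-1-yl]-3-methoxyphenyl]-5-methoxyphenyl}-3-[(3-hydroxy-4-methoxyphenyl)methyl]-4-(hydroxymethyl)oxolan-3-ol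
Conditions: H2 (1 atm), 10% Pd/C, EtOAc/MeOH 1:1, rt, followed by LC-MS and stopped at full debenzylation
Reagents that add atoms: none
Why: Catalytic hydrogenolysis of four aryl benzyl ethers, which cleave much faster than the cyclic benzylic ether under neutral conditions.

**Compound list**
1 | methyl 3-bromo-4-hydroxy-5-methoxybenzoate | COC(=O)c1cc(OC)c(O)c(Br)c1 | starting material
2 | methyl 4-(benzyloxy)-3-bromo-5-methoxybenzoate | COC(=O)c1cc(OC)c(OCc2ccccc2)c(Br)c1 | intermediate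
3 | tert-butyl acetate | CC(=O)OC(C)(C)C | starting material
4 | tert-butyl 3-Ar1-3-oxopropanoate | CC(C)(C)OC(=O)CC(=O)c1cc(OC)c(OCc2ccccc2)c(Br)c1 | intermediate
5 | methyl bromoacetate | COC(=O)CBr | starting material
6 | 1-tert-butyl 4-methyl 2-(Ar1-carbonyl)butanedioate (racemic, stereolabile) | COC(=O)CC(C(=O)OC(C)(C)C)C(=O)c1cc(OC)c(OCc2ccccc2)c(Br)c1 | intermediate
7 | 1-tert-butyl 4-methyl (2S)-2-[(S)-Ar1(hydroxy)methyl]butanedioate | COC(=O)C[C@H](C(=O)OC(C)(C)C)[C@H](O)c1cc(OC)c(OCc2ccccc2)c(Br)c1 | intermediate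
8 | tert-butyl (2S,3S)-2-Ar1-5-oxooxolane-3-carboxylate | O=C1C[C@H](C(=O)OC(C)(C)C)[C@@H](c2cc(OC)c(OCc3ccccc3)c(Br)c2)O1 | intermediate
9 | (2S,3S)-2-Ar1-5-oxooxolane-3-carboxylic acid | O=C1C[C@H](C(=O)O)[C@@H](c2cc(OC)c(OCc3ccccc3)c(Br)c2)O1 | intermediate
10 | (4R,5S)-5-Ar1-4-(hydroxymethyl)oxolan-2-one | O=C1C[C@H](CO)[C@@H](c2cc(OC)c(OCc3ccccc3)c(Br)c2)O1 | intermediate
11 | (4R,5S)-5-Ar1-4-[(TBDPS-oxy)methyl]oxolan-2-one | O=C1C[C@H](CO[Si](c2ccccc2)(c2ccccc2)C(C)(C)C)[C@@H](c2cc(OC)c(OCc3ccccc3)c(Br)c2)O1 | intermediate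
12 | [3-(benzyloxy)-4-methoxyphenyl]methanol | COc1ccc(CO)cc1OCc1ccccc1 | starting material
13 | 2-(benzyloxy)-4-(bromomethyl)-1-methoxybenzene | COc1ccc(CBr)cc1OCc1ccccc1 | intermediate
14 | (3S,4R,5S)-5-Ar1-3-{[3-(benzyloxy)-4-methoxyphenyl]methyl}-4-[(TBDPS-oxy)methyl]oxolan-2-one | O=C1[C@@H](Cc2ccc(OC)c(OCc3ccccc3)c2)[C@H](CO[Si](c2ccccc2)(c2ccccc2)C(C)(C)C)[C@@H](c2cc(OC)c(OCc3ccccc3)c(Br)c2)O1 | intermediate
15 | (3S,4R,5S)-5-Ar1-3-{[3-(benzyloxy)-4-methoxyphenyl]methyl}-3-hydroxy-4-[(TBDPS-oxy)methyl]oxolan-2-one | O=C1[C@](O)(Cc2ccc(OC)c(OCc3ccccc3)c2)[C@H](CO[Si](c2ccccc2)(c2ccccc2)C(C)(C)C)[C@@H](c2cc(OC)c(OCc3ccccc3)c(Br)c2)O1 | intermediate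
16 | (3S,4R,5S)-5-Ar1-3-{[3-(benzyloxy)-4-methoxyphenyl]methyl}-4-[(TBDPS-oxy)methyl]oxolane-2,3-diol (C2 epimers) | OC1[C@](O)(Cc2ccc(OC)c(OCc3ccccc3)c2)[C@H](CO[Si](c2ccccc2)(c2ccccc2)C(C)(C)C)[C@@H](c2cc(OC)c(OCc3ccccc3)c(Br)c2)O1 | intermediate
17 | (3S,4R,5S)-5-Ar1-3-{[3-(benzyloxy)-4-methoxyphenyl]methyl}-4-[(TBDPS-oxy)methyl]oxolan-3-ol | C1[C@](O)(Cc2ccc(OC)c(OCc3ccccc3)c2)[C@H](CO[Si](c2ccccc2)(c2ccccc2)C(C)(C)C)[C@@H](c2cc(OC)c(OCc3ccccc3)c(Br)c2)O1 | intermediate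
18 | (3S,4R,5S)-5-[4-(benzyloxy)-3-methoxy-5-(pinacolatoboryl)phenyl]-3-{[3-(benzyloxy)-4-methoxyphenyl]methyl}-4-[(TBDPS-oxy)methyl]oxolan-3-ol | C1[C@](O)(Cc2ccc(OC)c(OCc3ccccc3)c2)[C@H](CO[Si](c2ccccc2)(c2ccccc2)C(C)(C)C)[C@@H](c2cc(OC)c(OCc3ccccc3)c(B3OC(C)(C)C(C)(C)O3)c2)O1 | intermediate
19 | [4-(benzyloxy)-3-methoxyphenyl]methanol | COc1cc(CO)ccc1OCc1ccccc1 | starting material
20 | 1-(benzyloxy)-4-(bromomethyl)-2-methoxybenzene | COc1cc(CBr)ccc1OCc1ccccc1 | intermediate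
21 | (3S,4R,5S)-5-Ar1-3-{[4-(benzyloxy)-3-methoxyphenyl]methyl}-4-[(TBDPS-oxy)methyl]oxolan-2-one | O=C1[C@@H](Cc2ccc(OCc3ccccc3)c(OC)c2)[C@H](CO[Si](c2ccccc2)(c2ccccc2)C(C)(C)C)[C@@H](c2cc(OC)c(OCc3ccccc3)c(Br)c2)O1 | intermediate
22 | (3S,4R,5S)-5-Ar1-3-{[4-(benzyloxy)-3-methoxyphenyl]methyl}-3-hydroxy-4-[(TBDPS-oxy)methyl]oxolan-2-one | O=C1[C@](O)(Cc2ccc(OCc3ccccc3)c(OC)c2)[C@H](CO[Si](c2ccccc2)(c2ccccc2)C(C)(C)C)[C@@H](c2cc(OC)c(OCc3ccccc3)c(Br)c2)O1 | intermediate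
23 | (1S,2R,3S)-1-Ar1-3-{[4-(benzyloxy)-3-methoxyphenyl]methyl}-2-[(TBDPS-oxy)methyl]butane-1,3,4-triol | OC[C@](O)(Cc1ccc(OCc2ccccc2)c(OC)c1)[C@H](CO[Si](c1ccccc1)(c1ccccc1)C(C)(C)C)[C@@H](c1cc(OC)c(OCc2ccccc2)c(Br)c1)O | intermediate
24 | (2S,3S,4S)-4-Ar1-6-(benzyloxy)-2-(hydroxymethyl)-7-methoxy-3-[(TBDPS-oxy)methyl]-1,2,3,4-tetrahydronaphthalen-2-ol | COc1cc([C@H]2c3cc(OCc4ccccc4)c(OC)cc3C[C@@](O)(CO)[C@@H]2CO[Si](c2ccccc2)(c2ccccc2)C(C)(C)C)cc(Br)c1OCc1ccccc1 | intermediate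
25 | bis-TBDPS tetra-O-benzyl biaryl (name in step 19) | COc1ccc(C[C@@]2(O)CO[C@H](c3cc(OC)c(OCc4ccccc4)c(-c4cc([C@H]5c6cc(OCc7ccccc7)c(OC)cc6C[C@@](O)(CO)[C@@H]5CO[Si](c5ccccc5)(c5ccccc5)C(C)(C)C)cc(OC)c4OCc4ccccc4)c3)[C@H]2CO[Si](c2ccccc2)(c2ccccc2)C(C)(C)C)cc1OCc1ccccc1 | intermediate
26 | tetra-O-benzyl ether of the target (name in step 20) | COc1ccc(C[C@@]2(O)CO[C@H](c3cc(OC)c(OCc4ccccc4)c(-c4cc([C@H]5c6cc(OCc7ccccc7)c(OC)cc6C[C@@](O)(CO)[C@@H]5CO)cc(OC)c4OCc4ccccc4)c3)[C@H]2CO)cc1OCc1ccccc1 | intermediate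
27 | CNP0252244.1 (name in step 21) | COc1ccc(C[C@@]2(O)CO[C@H](c3cc(OC)c(O)c(-c4cc([C@H]5c6cc(O)c(OC)cc6C[C@@](O)(CO)[C@@H]5CO)cc(OC)c4O)c3)[C@H]2CO)cc1O | target

**Totals**
Total steps: 21. Longest linear sequence: 15 (steps 1–7, 9–13, 19–21).

**Steps most likely to fail, with fallbacks**

Step 4 (no ketoreductase may accept the branched keto diester or give the syn product). The fallback sets out from 6 and comes back at 10. It drops the dynamic resolution: the enzyme only reduces a plain aryl ketone, and the second centre is set by substrate control.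
- Treat 6 with CF3CO2H in CH2Cl2, then warm in PhMe (80 °C): the tert-butyl ester is lost and the β-keto acid 2-(Ar1-carbonyl)-4-methoxy-4-oxobutanoic acid F1 decarboxylates to the achiral γ-keto ester methyl 4-Ar1-4-oxobutanoate F2.
- A ketoreductase (same iPrOH/NADP+ system) gives methyl (4S)-4-Ar1-4-hydroxybutanoate F3, which closes (PPTS, PhMe) to (5S)-5-Ar1-oxolan-2-one F4.
- LiN(SiMe3)2/PhSeBr (THF, −78 °C) gives the selenide (5S)-5-Ar1-3-(phenylselanyl)oxolan-2-one F5. H2O2 (CH2Cl2, 0 °C) gives the selenoxide (5S)-5-Ar1-3-(benzeneseleninyl)oxolan-2-one F6, which undergoes syn-elimination to the butenolide (5S)-5-Ar1-furan-2(5H)-one F7.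
- CH2=CHMgBr/CuBr·SMe2/Me3SiCl (THF, −78 °C) adds anti to the aryl group to give (4R,5S)-5-Ar1-4-ethenyloxolan-2-one F8.
- Ozonolysis (O3, CH2Cl2/MeOH, −78 °C; Me2S) gives the aldehyde (2S,3S)-2-Ar1-5-oxooxolane-3-carbaldehyde F9, and NaBH4 added to the same flask gives 10.

Step 10 (conversion and face selectivity at the quaternary carbinol; step 16 is the same reaction on the sister compound). The fallback sets out from 11 and comes back at 15. It builds the carbinol by alkene dihydroxylation instead of enolate oxidation.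
- Alcohol 12 is oxidised (MnO2, CH2Cl2) to 3-(benzyloxy)-4-methoxybenzaldehyde F10.
- The lithium enolate of 11 (LiN(SiMe3)2, THF, −78 °C) adds to it to give the aldol adducts (3R,4R,5S)-5-Ar1-3-{[3-(benzyloxy)-4-methoxyphenyl](hydroxy)methyl}-4-[(TBDPS-oxy)methyl]oxolan-2-one F11 (carbinol epimers).
- MsCl/Et3N gives the mesylates F12, and DBU eliminates to the (3E,4R,5S)-3-arylidene lactone F13.
- OsO4 (cat.)/N-methylmorpholine N-oxide in acetone/H2O dihydroxylates from the face opposite the CH2OTBDPS arm to the diol (3R,4R,5S)-5-Ar1-3-hydroxy-3-{(S)-[3-(benzyloxy)-4-methoxyphenyl](hydroxy)methyl}-4-[(TBDPS-oxy)methyl]oxolan-2-one F14.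
- Et3SiH/CF3CO2H (CH2Cl2, −20 °C) removes the secondary benzylic OH by ionic hydrogenation (cation para to OMe) and gives 15.

Step 12 (silane reduction beside a free tertiary OH and an acid-labile 2-aryl ether). The fallback sets out from 15 and comes back at 17. The ring is closed at the other C–O bond.
- LiBH4 (THF, 0 °C) opens the lactone to (1S,2R,3S)-1-Ar1-3-{[3-(benzyloxy)-4-methoxyphenyl]methyl}-2-[(TBDPS-oxy)methyl]butane-1,3,4-triol F15.
- Camphorsulfonic acid (cat.) in CH2Cl2 at 0 °C ionises the benzylic alcohol and the primary OH closes the oxolane with the aryl trans to the neighbouring arm, giving 17. The reaction is stopped before the slower Friedel–Crafts closure sets in.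

**Further compounds**
F1 | step 4 | 2-(Ar1-carbonyl)-4-methoxy-4-oxobutanoic acid (racemic) | COC(=O)CC(C(=O)O)C(=O)c1cc(OC)c(OCc2ccccc2)c(Br)c1
F2 | step 4 | methyl 4-Ar1-4-oxobutanoate | COC(=O)CCC(=O)c1cc(OC)c(OCc2ccccc2)c(Br)c1
F3 | step 4 | methyl (4S)-4-Ar1-4-hydroxybutanoate | COC(=O)CC[C@H](O)c1cc(OC)c(OCc2ccccc2)c(Br)c1
F4 | step 4 | (5S)-5-Ar1-oxolan-2-one | O=C1CC[C@@H](c2cc(OC)c(OCc3ccccc3)c(Br)c2)O1
F5 | step 4 | (5S)-5-Ar1-3-(phenylselanyl)oxolan-2-one (C3 epimers) | O=C1C([Se]c2ccccc2)C[C@@H](c2cc(OC)c(OCc3ccccc3)c(Br)c2)O1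
F6 | step 4 | (5S)-5-Ar1-3-(benzeneseleninyl)oxolan-2-one | O=C1C([Se](=O)c2ccccc2)C[C@@H](c2cc(OC)c(OCc3ccccc3)c(Br)c2)O1
F7 | step 4 | (5S)-5-Ar1-furan-2(5H)-one | O=C1C=C[C@@H](c2cc(OC)c(OCc3ccccc3)c(Br)c2)O1
F8 | step 4 | (4R,5S)-5-Ar1-4-ethenyloxolan-2-one | O=C1C[C@H](C=C)[C@@H](c2cc(OC)c(OCc3ccccc3)c(Br)c2)O1
F9 | step 4 | (2S,3S)-2-Ar1-5-oxooxolane-3-carbaldehyde | O=C1C[C@H](C=O)[C@@H](c2cc(OC)c(OCc3ccccc3)c(Br)c2)O1
F10 | step 10 | 3-(benzyloxy)-4-methoxybenzaldehyde | COc1ccc(C=O)cc1OCc1ccccc1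
F11 | step 10 | (3R,4R,5S)-5-Ar1-3-{[3-(benzyloxy)-4-methoxyphenyl](hydroxy)methyl}-4-[(TBDPS-oxy)methyl]oxolan-2-one (carbinol epimers) | O=C1[C@@H](C(O)c2ccc(OC)c(OCc3ccccc3)c2)[C@H](CO[Si](c2ccccc2)(c2ccccc2)C(C)(C)C)[C@@H](c2cc(OC)c(OCc3ccccc3)c(Br)c2)O1
F12 | step 10 | methanesulfonate of F11 | O=C1[C@@H](C(OS(C)(=O)=O)c2ccc(OC)c(OCc3ccccc3)c2)[C@H](CO[Si](c2ccccc2)(c2ccccc2)C(C)(C)C)[C@@H](c2cc(OC)c(OCc3ccccc3)c(Br)c2)O1
F13 | step 10 | (3E,4R,5S)-5-Ar1-3-{[3-(benzyloxy)-4-methoxyphenyl]methylidene}-4-[(TBDPS-oxy)methyl]oxolan-2-one | O=C1/C(=C/c2ccc(OC)c(OCc3ccccc3)c2)[C@H](CO[Si](c2ccccc2)(c2ccccc2)C(C)(C)C)[C@@H](c2cc(OC)c(OCc3ccccc3)c(Br)c2)O1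
F14 | step 10 | (3R,4R,5S)-5-Ar1-3-hydroxy-3-{(S)-[3-(benzyloxy)-4-methoxyphenyl](hydroxy)methyl}-4-[(TBDPS-oxy)methyl]oxolan-2-one | O=C1[C@](O)([C@@H](O)c2ccc(OC)c(OCc3ccccc3)c2)[C@H](CO[Si](c2ccccc2)(c2ccccc2)C(C)(C)C)[C@@H](c2cc(OC)c(OCc3ccccc3)c(Br)c2)O1
F15 | step 12 | (1S,2R,3S)-1-Ar1-3-{[3-(benzyloxy)-4-methoxyphenyl]methyl}-2-[(TBDPS-oxy)methyl]butane-1,3,4-triol | OC[C@](O)(Cc1ccc(OC)c(OCc2ccccc2)c1)[C@H](CO[Si](c1ccccc1)(c1ccccc1)C(C)(C)C)[C@@H](c1cc(OC)c(OCc2ccccc2)c(Br)c1)O
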